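**Retrosynthetic overview**
1. The acetate and the alkyne carbon C1 go on last. Behind them stands a bicyclic bis-ether in which the oxepene (O7, C7–C12) is complete and C2–C6 with O6 are held as a 3,6-dihydro-2H-pyran, a temporary ring that masks O6 and fixes the 3Z double bond. It is unmasked by allylic oxidation, reduction to the lactol and one-carbon homologation.
2. Both rings come from one double ring-closing metathesis of an acyclic tetraene. C3=C4 closes the pyran (O6 allyl ether with the C6 arm) and C9=C10 closes the oxepene (C12 allyl with the C7 arm), pyran first, oxepene second, in the same flask. The pyran is opened again in the homologation step.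
3. Enabling feature: C4 and C9 are both alkene carbons one CH2 away from the threo C6/C7 glycol, so C4–C9 is a C2-symmetric 1,2-diol with two identical CH2–CH= arms. Bought as L-threitol, its hydroxyls are homotopic, so one mono-allylation tells O6 from O7. Making both arms prenyl (trisubstituted) keeps the catalyst off C4 and C9 and so bars the cyclohexene between the vicinal arms.
4. The tetraene is built on O7: glycolate ether, auxiliary-controlled allylation (C12), chelation-controlled ethyl addition and inversion to the bromide (C13).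

Key step: step 11

Remark: the chain is numbered C1 (alkyne CH) to C15 (CH3); O6 is the acetate oxygen and O7 the ring oxygen between C7 and C12. The target is read as (6S,7S,12R,13S), 3Z, with the C7 and C12 substituents cis on the oxepene.

**Step 1**
Reactants: 1 (4S,5S)-(2,2-dimethyl-1,3-dioxolane-4,5-diyl)bis(methylene) bis(4-methylbenzenesulfonate) (1,4-di-O-tosyl-2,3-O-isopropylidene-L-threitol); 2 2-methylprop-1-enylmagnesium bromide
Product: 3 (4S,5S)-2,2-dimethyl-4,5-bis(3-methylbut-2-en-1-yl)-1,3-dioxolane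
Conditions: 2 (4 equiv), CuI (20 mol%), THF, −30 °C → rt
Reagents that add atoms: 2-methylprop-1-enylmagnesium bromide, CC(C)=C[Mg]Br
Why: Copper-catalysed cross-coupling of the alkenyl Grignard reagent with the two primary tosylates (SN2 displacement by the alkenyl cuprate) should install both 3-methylbut-2-enyl arms at once; C6 and C7 are bought with L-threitol and are not touched.

**Step 2**
Reactants: 3 (4S,5S)-2,2-dimethyl-4,5-bis(3-methylbut-2-en-1-yl)-1,3-dioxolane
Product: 4 (5S,6S)-2,9-dimethyldeca-2,8-diene-5,6-diol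
Conditions: AcOH/H2O (4:1), 45 °C
Reagents that add atoms: none
Why: Acid-catalysed acetal hydrolysis of the strained trans-dioxolane should be complete under conditions too mild to protonate the trisubstituted alkenes; no stereocentre is involved.

**Step 3**
Reactants: 4 (5S,6S)-2,9-dimethyldeca-2,8-diene-5,6-diol; 5 allyl bromide
Product: 6 (5S,6S)-2,9-dimethyl-6-(prop-2-en-1-yloxy)deca-2,8-dien-5-ol
Conditions: NaH (1.0 equiv), 5 (1.0 equiv), n-Bu4NI (cat.), THF/DMF, 0 °C → rt
Reagents that add atoms: allyl bromide, C=CCBr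
Why: Williamson ether synthesis on a C2-symmetric diol whose two hydroxyl groups are homotopic, so mono-alkylation can give only one mono-ether (recovered 4 is recycled); the allyl group protects O6 up to step 11 and then serves as the metathesis tether.

**Step 4**
Reactants: 6 (5S,6S)-2,9-dimethyl-6-(prop-2-en-1-yloxy)deca-2,8-dien-5-ol; 7 bromoacetic acid
Product: 8 2-{[(5S,6S)-2,9-dimethyl-6-(prop-2-en-1-yloxy)deca-2,8-dien-5-yl]oxy}acetic acid
Conditions: NaH (3 equiv), 7, THF, 0 °C → rt; aq. HCl work-up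
Reagents that add atoms: bromoacetic acid, OC(=O)CBr
Why: Williamson ether synthesis of the remaining secondary alkoxide with sodium bromoacetate, a standard entry to glycolate ethers of hindered alcohols; no stereocentre changes.

**Step 5**
Reactants: 8 2-{[(5S,6S)-2,9-dimethyl-6-(prop-2-en-1-yloxy)deca-2,8-dien-5-yl]oxy}acetic acid; 9 pivaloyl chloride; 10 (S)-4-benzyl-2-oxazolidinone
Product: 12 (4S)-4-benzyl-3-({[(5S,6S)-2,9-dimethyl-6-(prop-2-en-1-yloxy)deca-2,8-dien-5-yl]oxy}acetyl)-1,3-oxazolidin-2-one, via mixed pivalic anhydride 11 (not isolated)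
Conditions: 9, Et3N, THF, −20 °C; then 10, LiCl, rt
Reagents that add atoms: (S)-4-benzyl-2-oxazolidinone, O=C1N[C@@H](Cc2ccccc2)CO1; pivaloyl chloride, CC(C)(C)C(Cl)=O, leaves atoms only in 11
Why: N-acylation of the oxazolidinone through the mixed pivalic anhydride (attack at the less hindered glycolyl carbonyl, LiCl/Et3N activation) should give the imide; no stereocentre changes.

**Step 6**
Reactants: 12 (4S)-4-benzyl-3-({[(5S,6S)-2,9-dimethyl-6-(prop-2-en-1-yloxy)deca-2,8-dien-5-yl]oxy}acetyl)-1,3-oxazolidin-2-one; 13 allyl iodide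
Product: 15 (4S)-4-benzyl-3-[(2R)-2-{[(5S,6S)-2,9-dimethyl-6-(prop-2-en-1-yloxy)deca-2,8-dien-5-yl]oxy}pent-4-enoyl]-1,3-oxazolidin-2-one, via sodium Z-enolate 14 (not isolated)
Conditions: NaN(SiMe3)2, THF, −78 °C; 13, −78 → −45 °C
Reagents that add atoms: allyl iodide, C=CCI
Why: Evans alkylation: the chelated sodium Z-enolate is shielded on one face by the benzyl group, so allyl iodide should enter from the other face and set C12 as R.

**Step 7**
Reactants: 15 (4S)-4-benzyl-3-[(2R)-2-{[(5S,6S)-2,9-dimethyl-6-(prop-2-en-1-yloxy)deca-2,8-dien-5-yl]oxy}pent-4-enoyl]-1,3-oxazolidin-2-one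
Product: 16 (2R)-2-{[(5S,6S)-2,9-dimethyl-6-(prop-2-en-1-yloxy)deca-2,8-dien-5-yl]oxy}pent-4-en-1-ol
Conditions: LiBH4, MeOH (1 equiv), Et2O, 0 °C
Reagents that add atoms: none
Why: Reductive cleavage of the N-acyl oxazolidinone by LiBH4 at the exocyclic carbonyl should release the primary alcohol and the auxiliary without touching C12 or the alkenes.

**Step 8**
Reactants: 16 (2R)-2-{[(5S,6S)-2,9-dimethyl-6-(prop-2-en-1-yloxy)deca-2,8-dien-5-yl]oxy}pent-4-en-1-ol
Product: 17 (2R)-2-{[(5S,6S)-2,9-dimethyl-6-(prop-2-en-1-yloxy)deca-2,8-dien-5-yl]oxy}pent-4-enal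
Conditions: Dess–Martin periodinane, NaHCO3, CH2Cl2, 0 °C → rt
Reagents that add atoms: none
Why: Dess–Martin oxidation under buffered, non-epimerising conditions should give the α-alkoxy aldehyde, which is used at once so that C12 keeps its configuration.

**Step 9**
Reactants: 17 (2R)-2-{[(5S,6S)-2,9-dimethyl-6-(prop-2-en-1-yloxy)deca-2,8-dien-5-yl]oxy}pent-4-enal; 18 ethylmagnesium bromide
Product: 19 (3R,4R)-4-{[(5S,6S)-2,9-dimethyl-6-(prop-2-en-1-yloxy)deca-2,8-dien-5-yl]oxy}hept-6-en-3-ol
Conditions: MgBr2·OEt2 (3 equiv), CH2Cl2, −78 °C; then 18 (Et2O solution), −78 °C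
Reagents that add atoms: ethylmagnesium bromide, CC[Mg]Br
Why: Cram-chelate controlled Grignard addition: magnesium bridges the aldehyde oxygen and O7 in a five-membered chelate and ethyl adds from the face of the C12 hydrogen, which should set C13 as R, syn to O7.

**Step 10**
Reactants: 19 (3R,4R)-4-{[(5S,6S)-2,9-dimethyl-6-(prop-2-en-1-yloxy)deca-2,8-dien-5-yl]oxy}hept-6-en-3-ol; 20 tetrabromomethane
Product: 21 (5S,6S)-5-{[(4R,5S)-5-bromohept-1-en-4-yl]oxy}-2,9-dimethyl-6-(prop-2-en-1-yloxy)deca-2,8-diene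
Conditions: 20, P(n-C8H17)3, toluene, 70 °C
Reagents that add atoms: tetrabromomethane, BrC(Br)(Br)Br
Why: Appel reaction: bromide displaces the alkoxyphosphonium group by SN2 with inversion, which should turn (13R)-OH into (13S)-Br.

**Step 11**
Reactants: 21 (5S,6S)-5-{[(4R,5S)-5-bromohept-1-en-4-yl]oxy}-2,9-dimethyl-6-(prop-2-en-1-yloxy)deca-2,8-diene
Product: 23 (2S)-2-[(2S,7R)-7-[(1S)-1-bromopropyl]-2,3,6,7-tetrahydrooxepin-2-yl]-3,6-dihydro-2H-pyran, via dihydropyran diene 22 (not isolated)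
Conditions: second-generation Hoveyda–Grubbs catalyst RuCl2(H2IMes)(=CH–C6H4-2-O-i-Pr) (10 mol%), toluene (2 mM), 70 °C, argon sparge
Reagents that add atoms: none
Why: Each monosubstituted alkene (O6-allyl, C12-allyl) loads the ruthenium alkylidene, and each carbene closes by [2+2] cycloaddition/cycloreversion on the nearest trisubstituted prenyl arm with loss of 2-methylpropene, first C3=C4 (pyran, giving 22) and then C9=C10 (oxepene). The closest known reaction types are ring-closing metathesis of allyl homoallyl ethers to 3,6-dihydro-2H-pyrans and of α,α'-disubstituted bis-homoallylic ethers to oxepenes, here run as a double ring-closing metathesis of one tetraene. Both rings close in the ordinary ring-closing mode with the new double bond inside the ring, six-membered for the pyran and seven-membered for the oxepene, and both new alkenes are necessarily cis, so the later 3Z geometry is fixed here. No stereocentre is formed or touched: C6, C7, C12 and C13 are carried through, and the cis relation of the oxepene substituents follows from their configurations. The selectivity needed is the pairing O6-allyl/C6 arm and C12-allyl/C7 arm instead of a cyclohexene between the vicinal C6 and C7 arms; it is secured because trisubstituted alkenes are not loaded by the catalyst, so no carbene sits on C4 or C9, while each loaded carbene finds its partner in a six- or seven-membered relationship. Gauche O–C–C–O (C6–C7) and O–C–C–Br (C12–C13) preferences fold the ether toward the oxepene closure, and high dilution keeps the two terminal alkenes from coupling between molecules.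

**Step 12**
Reactants: 23 (2S)-2-[(2S,7R)-7-[(1S)-1-bromopropyl]-2,3,6,7-tetrahydrooxepin-2-yl]-3,6-dihydro-2H-pyran; 24 pyridinium chlorochromate
Product: 25 (6S)-6-[(2S,7R)-7-[(1S)-1-bromopropyl]-2,3,6,7-tetrahydrooxepin-2-yl]-5,6-dihydro-2H-pyran-2-one
Conditions: pyridinium chlorochromate [C5H5NH][CrO3Cl] (4 equiv), Celite, CH2Cl2, 40 °C
Reagents that add atoms: pyridinium chlorochromate, [O-][Cr](=O)(=O)Cl.c1cc[nH+]cc1
Why: Allylic oxidation of a cyclic allylic ether by hexavalent chromium: the pyran C2–H bonds are the only ones that are both allylic and α to oxygen, so the unsaturated lactone should form without touching the oxepene or the bromide; no stereocentre changes.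

**Step 13**
Reactants: 25 (6S)-6-[(2S,7R)-7-[(1S)-1-bromopropyl]-2,3,6,7-tetrahydrooxepin-2-yl]-5,6-dihydro-2H-pyran-2-one
Product: 26 (6S)-6-[(2S,7R)-7-[(1S)-1-bromopropyl]-2,3,6,7-tetrahydrooxepin-2-yl]-5,6-dihydro-2H-pyran-2-ol (both anomers)
Conditions: i-Bu2AlH (1.1 equiv), CH2Cl2, −78 °C
Reagents that add atoms: none
Why: 1,2-Reduction of the unsaturated lactone by i-Bu2AlH at −78 °C should stop at the aluminium hemiacetal, which gives the lactol on work-up; the anomeric centre is not carried into the target.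

**Step 14**
Reactants: 26 (6S)-6-[(2S,7R)-7-[(1S)-1-bromopropyl]-2,3,6,7-tetrahydrooxepin-2-yl]-5,6-dihydro-2H-pyran-2-ol; 27 trimethylsilyldiazomethane
Product: 28 (1S,3Z)-1-[(2S,7R)-7-[(1S)-1-bromopropyl]-2,3,6,7-tetrahydrooxepin-2-yl]hex-3-en-5-yn-1-ol
Conditions: 27 (2.5 equiv), LiN(i-Pr)2 (2.5 equiv), THF, −78 °C; add 26; −78 → 0 °C
Reagents that add atoms: trimethylsilyldiazomethane, C[Si](C)(C)C=[N+]=[N-]
Why: Colvin rearrangement (Seyferth–Gilbert-type homologation): the lactol opens to the Z-hydroxy-enal, lithiated trimethylsilyldiazomethane adds 1,2, Peterson-type loss of Me3SiOLi and N2 gives an alkylidene carbene whose 1,2-hydrogen shift forms the C1≡C2 alkyne, and the C3=C4 bond should keep the cis geometry fixed by the ring because it is never broken.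

**Step 15**
Reactants: 28 (1S,3Z)-1-[(2S,7R)-7-[(1S)-1-bromopropyl]-2,3,6,7-tetrahydrooxepin-2-yl]hex-3-en-5-yn-1-ol; 29 acetic anhydride
Product: 30 (1S,3Z)-1-[(2S,7R)-7-[(1S)-1-bromopropyl]-2,3,6,7-tetrahydrooxepin-2-yl]hex-3-en-5-yn-1-yl acetate
Conditions: 29, pyridine, DMAP (cat.), CH2Cl2, 0 °C → rt
Reagents that add atoms: acetic anhydride, CC(=O)OC(C)=O
Why: DMAP-catalysed acylation of the secondary alcohol with retention at C6 should give the target.

**Compound list**
1 | (4S,5S)-(2,2-dimethyl-1,3-dioxolane-4,5-diyl)bis(methylene) bis(4-methylbenzenesulfonate) | Cc1ccc(cc1)S(=O)(=O)OC[C@@H]2OC(C)(C)O[C@H]2COS(=O)(=O)c3ccc(C)cc3 | starting material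
2 | 2-methylprop-1-enylmagnesium bromide | CC(C)=C[Mg]Br | starting material
3 | (4S,5S)-2,2-dimethyl-4,5-bis(3-methylbut-2-en-1-yl)-1,3-dioxolane | CC(C)=CC[C@@H]1OC(C)(C)O[C@H]1CC=C(C)C | intermediate
4 | (5S,6S)-2,9-dimethyldeca-2,8-diene-5,6-diol | CC(C)=CC[C@H](O)[C@@H](O)CC=C(C)C | intermediate
5 | allyl bromide | C=CCBr | starting material
6 | (5S,6S)-2,9-dimethyl-6-(prop-2-en-1-yloxy)deca-2,8-dien-5-ol | CC(C)=CC[C@H](OCC=C)[C@@H](O)CC=C(C)C | intermediate
7 | bromoacetic acid | OC(=O)CBr | starting material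
8 | 2-{[(5S,6S)-2,9-dimethyl-6-(prop-2-en-1-yloxy)deca-2,8-dien-5-yl]oxy}acetic acid | CC(C)=CC[C@H](OCC=C)[C@@H](OCC(O)=O)CC=C(C)C | intermediate
9 | pivaloyl chloride | CC(C)(C)C(Cl)=O | starting material
10 | (S)-4-benzyl-2-oxazolidinone | O=C1N[C@@H](Cc2ccccc2)CO1 | starting material
11 | mixed anhydride of 8 with pivalic acid | CC(C)=CC[C@H](OCC=C)[C@@H](OCC(=O)OC(=O)C(C)(C)C)CC=C(C)C | intermediate
12 | (4S)-4-benzyl-3-({[(5S,6S)-2,9-dimethyl-6-(prop-2-en-1-yloxy)deca-2,8-dien-5-yl]oxy}acetyl)-1,3-oxazolidin-2-one | CC(C)=CC[C@H](OCC=C)[C@@H](OCC(=O)N1[C@@H](Cc2ccccc2)COC1=O)CC=C(C)C | intermediate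
13 | allyl iodide | C=CCI | starting material
14 | sodium Z-enolate of 12 | CC(C)=CC[C@H](OCC=C)[C@@H](O/C=C(\[O-])N1[C@@H](Cc2ccccc2)COC1=O)CC=C(C)C.[Na+] | intermediate
15 | (4S)-4-benzyl-3-[(2R)-2-{[(5S,6S)-2,9-dimethyl-6-(prop-2-en-1-yloxy)deca-2,8-dien-5-yl]oxy}pent-4-enoyl]-1,3-oxazolidin-2-one | CC(C)=CC[C@H](OCC=C)[C@@H](O[C@H](CC=C)C(=O)N1[C@@H](Cc2ccccc2)COC1=O)CC=C(C)C | intermediate
16 | (2R)-2-{[(5S,6S)-2,9-dimethyl-6-(prop-2-en-1-yloxy)deca-2,8-dien-5-yl]oxy}pent-4-en-1-ol | CC(C)=CC[C@H](OCC=C)[C@@H](O[C@H](CC=C)CO)CC=C(C)C | intermediate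
17 | (2R)-2-{[(5S,6S)-2,9-dimethyl-6-(prop-2-en-1-yloxy)deca-2,8-dien-5-yl]oxy}pent-4-enal | CC(C)=CC[C@H](OCC=C)[C@@H](O[C@H](CC=C)C=O)CC=C(C)C | intermediate
18 | ethylmagnesium bromide | CC[Mg]Br | starting material
19 | (3R,4R)-4-{[(5S,6S)-2,9-dimethyl-6-(prop-2-en-1-yloxy)deca-2,8-dien-5-yl]oxy}hept-6-en-3-ol | CC(C)=CC[C@H](OCC=C)[C@@H](O[C@H](CC=C)[C@H](O)CC)CC=C(C)C | intermediate
20 | tetrabromomethane | BrC(Br)(Br)Br | starting material
21 | (5S,6S)-5-{[(4R,5S)-5-bromohept-1-en-4-yl]oxy}-2,9-dimethyl-6-(prop-2-en-1-yloxy)deca-2,8-diene | CC(C)=CC[C@H](OCC=C)[C@@H](O[C@H](CC=C)[C@@H](Br)CC)CC=C(C)C | intermediate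
22 | (2S)-2-[(1S)-1-{[(4R,5S)-5-bromohept-1-en-4-yl]oxy}-4-methylpent-3-en-1-yl]-3,6-dihydro-2H-pyran | C1=CC[C@H](OC1)[C@@H](O[C@H](CC=C)[C@@H](Br)CC)CC=C(C)C | intermediate
23 | (2S)-2-[(2S,7R)-7-[(1S)-1-bromopropyl]-2,3,6,7-tetrahydrooxepin-2-yl]-3,6-dihydro-2H-pyran | C1=CC[C@H](OC1)[C@@H]2CC=CC[C@H]([C@@H](Br)CC)O2 | intermediate
24 | pyridinium chlorochromate | [O-][Cr](=O)(=O)Cl.c1cc[nH+]cc1 | starting material
25 | (6S)-6-[(2S,7R)-7-[(1S)-1-bromopropyl]-2,3,6,7-tetrahydrooxepin-2-yl]-5,6-dihydro-2H-pyran-2-one | O=C1C=CC[C@H](O1)[C@@H]2CC=CC[C@H]([C@@H](Br)CC)O2 | intermediate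
26 | (6S)-6-[(2S,7R)-7-[(1S)-1-bromopropyl]-2,3,6,7-tetrahydrooxepin-2-yl]-5,6-dihydro-2H-pyran-2-ol (both anomers) | OC1C=CC[C@H](O1)[C@@H]2CC=CC[C@H]([C@@H](Br)CC)O2 | intermediate
27 | trimethylsilyldiazomethane | C[Si](C)(C)C=[N+]=[N-] | starting material
28 | (1S,3Z)-1-[(2S,7R)-7-[(1S)-1-bromopropyl]-2,3,6,7-tetrahydrooxepin-2-yl]hex-3-en-5-yn-1-ol | C#C/C=C\C[C@H](O)[C@@H]1CC=CC[C@H]([C@@H](Br)CC)O1 | intermediate
29 | acetic anhydride | CC(=O)OC(C)=O | starting material
30 | (1S,3Z)-1-[(2S,7R)-7-[(1S)-1-bromopropyl]-2,3,6,7-tetrahydrooxepin-2-yl]hex-3-en-5-yn-1-yl acetate | C#C/C=C\C[C@H](OC(C)=O)[C@@H]1CC=CC[C@H]([C@@H](Br)CC)O1 | target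

**Step count and risks**
Total step count: 15. Longest linear sequence: 15 steps (1 → 30).

Steps most likely to fail:

Step 11. The two terminal alkenes of 21 may couple between molecules faster than the slower seven-membered closure onto a trisubstituted alkene, or the O-allyl carbene may close onto the more distant C7 arm, so that oligomers and crossed rings accumulate. The fallback separates the two closures in time. It sets out from imide 12, which has only one terminal alkene. Ring-closing metathesis (second-generation Grubbs catalyst RuCl2(H2IMes)(PCy3)(=CHPh), CH2Cl2, 40 °C) should close the pyran alone and give pyran imide F1. Deprotonation (NaN(SiMe3)2, THF, −78 °C) gives its sodium enolate F2, and allyl iodide the allylated imide F3. LiBH4 then gives primary alcohol F4, Dess–Martin oxidation gives aldehyde F5, chelation-controlled EtMgBr addition (MgBr2·OEt2, CH2Cl2, −78 °C) gives carbinol F6, and CBr4/P(n-C8H17)3 gives the bromide. The fallback comes back to the route at 22, now an isolated compound, whose single terminal alkene can only close the oxepene onto the C7 arm under the conditions of step 11.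

Step 14. The ring-opened Z-enal may isomerise to the E-enal or take up the nucleophile in the conjugate sense before homologation, or the lactol may open too slowly at low temperature. The fallback builds C1 by a Wittig-type olefination followed by elimination (Corey–Fuchs sequence). It sets out from lactol 26: dibromomethylenation with the preformed ylide (CBr4, PPh3, Zn, CH2Cl2, rt) should give (1S,3Z)-6,6-dibromo-1-[(2S,7R)-7-[(1S)-1-bromopropyl]-2,3,6,7-tetrahydrooxepin-2-yl]hexa-3,5-dien-1-ol F7. n-BuLi (3 equiv, THF, −78 °C; then NH4Cl) should convert it by bromine–lithium exchange and 1,2-shift into the alkyne. The fallback comes back to the route at 28.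

Step 10. The neighbouring ether oxygen O7 may take part in the ionisation of the alkoxyphosphonium intermediate, which would lead to retention or a shifted ether, or elimination may take over at 70 °C. The fallback is a two-step activation and displacement at low temperature. It sets out from alcohol 19: ClCH2SO2Cl and 2,6-lutidine (CH2Cl2, 0 °C) should give the chloromethanesulfonate F8, and LiBr (THF, rt) should displace it by SN2 with inversion. The fallback comes back to the route at 21.

**Further compounds**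
F1 | step 11 | (4S)-4-benzyl-3-[({(1S)-1-[(2S)-3,6-dihydro-2H-pyran-2-yl]-4-methylpent-3-en-1-yl}oxy)acetyl]-1,3-oxazolidin-2-one | C1=CC[C@H](OC1)[C@@H](OCC(=O)N2[C@@H](Cc3ccccc3)COC2=O)CC=C(C)C
F2 | step 11 | sodium Z-enolate of F1 | C1=CC[C@H](OC1)[C@@H](O/C=C(\[O-])N2[C@@H](Cc3ccccc3)COC2=O)CC=C(C)C.[Na+]
F3 | step 11 | (4S)-4-benzyl-3-[(2R)-2-({(1S)-1-[(2S)-3,6-dihydro-2H-pyran-2-yl]-4-methylpent-3-en-1-yl}oxy)pent-4-enoyl]-1,3-oxazolidin-2-one | C1=CC[C@H](OC1)[C@@H](O[C@H](CC=C)C(=O)N2[C@@H](Cc3ccccc3)COC2=O)CC=C(C)C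
F4 | step 11 | (2R)-2-({(1S)-1-[(2S)-3,6-dihydro-2H-pyran-2-yl]-4-methylpent-3-en-1-yl}oxy)pent-4-en-1-ol | C1=CC[C@H](OC1)[C@@H](O[C@H](CC=C)CO)CC=C(C)C
F5 | step 11 | (2R)-2-({(1S)-1-[(2S)-3,6-dihydro-2H-pyran-2-yl]-4-methylpent-3-en-1-yl}oxy)pent-4-enal | C1=CC[C@H](OC1)[C@@H](O[C@H](CC=C)C=O)CC=C(C)C
F6 | step 11 | (3R,4R)-4-({(1S)-1-[(2S)-3,6-dihydro-2H-pyran-2-yl]-4-methylpent-3-en-1-yl}oxy)hept-6-en-3-ol | C1=CC[C@H](OC1)[C@@H](O[C@H](CC=C)[C@H](O)CC)CC=C(C)C
F7 | step 14 | (1S,3Z)-6,6-dibromo-1-[(2S,7R)-7-[(1S)-1-bromopropyl]-2,3,6,7-tetrahydrooxepin-2-yl]hexa-3,5-dien-1-ol | BrC(Br)=C/C=C\C[C@H](O)[C@@H]1CC=CC[C@H]([C@@H](Br)CC)O1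
F8 | step 10 | (3R,4R)-4-{[(5S,6S)-2,9-dimethyl-6-(prop-2-en-1-yloxy)deca-2,8-dien-5-yl]oxy}hept-6-en-3-yl chloromethanesulfonate | CC(C)=CC[C@H](OCC=C)[C@@H](O[C@H](CC=C)[C@H](OS(=O)(=O)CCl)CC)CC=C(C)C
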